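**Plan**

- Retrosynthesis (longipinane numbering: C1 ketone, C2=C3, bridgeheads C4 and C11, C5, C6 = CMe2, C7, C8, C9, C10 = quaternary C–Me): cut the O9 tiglate; then the O7 senecioate together with the C9–H bond (Evans–Tishchenko); then C7–O (conjugate borylation); then the cyclobutane bond C10–C11; then C9–C10 (one-carbon ring enlargement); last the Diels–Alder bonds C3–C4 and C5–C11.
- Forward: a Diels–Alder reaction builds the cyclohexene ring on a cyclohexadienone (cis-decalin); a radical 1,2-acyl shift enlarges the dienone-derived ring to seven; Saegusa–Ito oxidation gives the cis-fused bicyclo[5.4.0]undecadienedione 9; closure of C10–C11 then creates the cyclobutane, that is, the bicyclo[3.1.1]heptenone bridged by the seven-membered ring.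
- Enabling feature: C10–C11 is the central bond of a 1,4-dicarbonyl array (C1 ketone, C9 at the ketone level). In 9 these two carbons are the α′ positions of the two enones (the γ position of the seven-ring enone is the quaternary C6) and sit gauche across the ring-fusion bond C4–C5, so a bis-dienolate can be oxidised to close the four-membered ring.
- Stereochemistry: absolute configuration from a catalytic enantioselective Diels–Alder desymmetrisation (C5); C4 from hydrogen-atom transfer anti to the Diels–Alder-derived methyl stereocenter, which is erased afterwards; C10 and C11 from the cis ring fusion in the key step, where both epimers at the future C10 converge; C7 from ligand-controlled borylation; C9 from intramolecular 1,3-anti hydride delivery.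

Key step: step 7

Remark: the sense of induction of the chiral catalysts in steps 3 and 8 is assumed to follow the catalyst antipode, and the antipode giving the drawn enantiomer is used.
Remark: 6–10 are carried as mixtures at centers that become planar or are removed later; these centers are left undefined in the SMILES.

**Route**

Step 1
Reactants: 1 4,4-dimethylcyclohex-2-en-1-one
Product: 2 4,4-dimethylcyclohexa-2,5-dien-1-one
Conditions: DDQ, dioxane, reflux
Reagents that add atoms: none
Why: DDQ dehydrogenation of a 4,4-disubstituted cyclohexenone to the cross-conjugated dienone (the quaternary C4 prevents aromatisation); no stereocenter is formed.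

Step 2
Reactants: 3 (E)-pent-3-en-2-one
Product: 4 (E)-2-(tert-butyldimethylsilyloxy)penta-1,3-diene
Conditions: LDA, THF, −78 °C; TBSOTf
Reagents that add atoms: tert-butyldimethylsilyl triflate, CC(C)(C)[Si](C)(C)OS(=O)(=O)C(F)(F)F
Why: Kinetic α′-deprotonation of the enone and O-silylation (silyl dienol ether formation) should give the 2-silyloxy diene with the E alkene untouched.

Step 3
Reactants: 2 4,4-dimethylcyclohexa-2,5-dien-1-one; 4 (E)-2-(tert-butyldimethylsilyloxy)penta-1,3-diene
Product: 5 (4aR,8S,8aS)-6-(tert-butyldimethylsilyloxy)-4,4,8-trimethyl-4a,5,8,8a-tetrahydronaphthalen-1(4H)-one (cis-fused, H4a, H8 and H8a mutually cis)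
Conditions: diphenylprolinol-derived o-tolyl oxazaborolidine activated with Tf2NH (20 mol %), CH2Cl2, −78 to −40 °C
Reagents that add atoms: none
Why: Catalytic enantioselective Diels–Alder reaction that desymmetrises the achiral dienone: the 2-silyloxy and 4-methyl groups both direct the diene CH2 terminus to the β-carbon, suprafacial addition gives the cis ring fusion, endo approach puts the C8 methyl cis to the acyl carbon, and the chiral Lewis acid selects one of the two enantiotopic faces of an enone double bond and so fixes C4a.

Step 4
Reactants: 5 (4aR,8S,8aS)-6-(tert-butyldimethylsilyloxy)-4,4,8-trimethyl-4a,5,8,8a-tetrahydronaphthalen-1(4H)-one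
Product: 7 O-phenyl thionocarbonate of the C8a 1-hydroxyethyl aldol of 5 (C4a and C8 as in 5), via lithium aldolate 6 (not isolated)
Conditions: LDA, THF, −78 °C; CH3CHO; then PhOC(S)Cl, −78 to 0 °C
Reagents that add atoms: acetaldehyde, CC=O; O-phenyl chlorothionoformate, S=C(Cl)Oc1ccccc1
Why: α′-Deprotonation (C4 is quaternary, so C8a is the only enolisable carbon) and aldol addition to acetaldehyde attach the future C10 carbon, and in situ O-thioacylation installs a Barton–McCombie radical precursor; the new centers (C8a and the carbinol carbon) are inconsequential because both become planar in steps 5 and 7.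

Step 5
Reactants: 7 O-phenyl thionocarbonate of the C8a 1-hydroxyethyl aldol of 5
Product: 8 (1S,7R,11R)-9-(tert-butyldimethylsilyloxy)-2,6,6,11-tetramethylbicyclo[5.4.0]undeca-4,9-dien-3-one (cis-fused, C2 epimers)
Conditions: Bu3SnH (slow addition), AIBN, PhH, 80 °C
Reagents that add atoms: none
Why: Dowd–Beckwith ring enlargement: the secondary radical from Barton–McCombie fragmentation adds 3-exo to the ketone carbonyl, β-scission of the cyclopropyloxy radical (1,2-acyl shift) gives the more stable tertiary ring-fusion radical, and this should take hydrogen from Bu3SnH anti to the neighbouring C11 methyl, restoring the cis ring fusion.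

Step 6
Reactants: 8 (1S,7R,11R)-9-(tert-butyldimethylsilyloxy)-2,6,6,11-tetramethylbicyclo[5.4.0]undeca-4,9-dien-3-one
Product: 9 (1S,7R)-2,6,6,11-tetramethylbicyclo[5.4.0]undeca-4,10-diene-3,9-dione (cis-fused, C2 epimers)
Conditions: Pd(OAc)2, MeCN, rt
Reagents that add atoms: none
Why: Saegusa–Ito oxidation: the Pd(II) enolate formed from the silyl enol ether undergoes β-hydride elimination toward C11, giving the 11-methyl enone regiospecifically and erasing the auxiliary C11 stereocenter.

Step 7
Reactants: 9 (1S,7R)-2,6,6,11-tetramethylbicyclo[5.4.0]undeca-4,10-diene-3,9-dione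
Product: 11 (4R,5S,10R,11R)-longipina-2,7-diene-1,9-dione, via dilithium bis-dienolate 10 (not isolated)
Conditions: LDA (2.3 equiv), THF, −78 °C; Fe(acac)3 (2.2 equiv), −78 °C to rt, high dilution
Reagents that add atoms: none
Why: Proposed new method: double kinetic α′-deprotonation gives the bis(cross-conjugated lithium dienolate) 10 (enolate double bonds C2=C3 and C8=C9, bicyclo numbering of 9); Fe(III) oxidises one enolate to an α-keto radical, this adds to the carbon terminus of the second enolate, and a second one-electron oxidation of the resulting ketyl gives the 1,4-diketone, so the C2–C8 bond (C10–C11 of the longipinane) is formed as the central bond of a 1,4-dicarbonyl array. The closest known reaction type is the intramolecular oxidative coupling of two enolates with Fe(III) or Cu(II) salts (ring-forming 1,4-dicarbonyl synthesis, including cyclobutane-1,2-dicarboxylates from adipate dienolates); what has not been shown is four-ring closure between two ketone dienolates with creation of a quaternary carbon. The ring closes as a cyclobutane by 4-exo-trig attack of the radical on the neighbouring enolate carbon, which at once completes the bicyclo[3.1.1]hept-3-en-2-one and leaves the seven-membered ring bridging the other two cyclobutane carbons. Both new stereocenters (quaternary C10 and C11, longipinane numbering) are controlled by the cis ring fusion of 9: C8 can reach the C2 enolate only from the face of the seven-membered ring that carries the six-membered ring, so one configuration is possible, and because C2 is planar in 10 both C2 epimers of 9 converge on one product. The step needs α′- over γ-enolisation and intra- over intermolecular coupling; the first is secured by LDA at −78 °C and the quaternary γ-carbon C6, the second by the gauche arrangement of C2 and C8 across the C1–C7 bond and by dilution, and the strained 4-exo closure should be made irreversible by fast oxidation of the ketyl radical anion.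

Step 8
Reactants: 11 (4R,5S,10R,11R)-longipina-2,7-diene-1,9-dione
Product: 13 (4R,5S,7R,10R,11R)-7-hydroxylongipin-2-ene-1,9-dione, via C7 pinacol boronate 12 (not isolated)
Conditions: B2pin2, CuCl (5 mol %), chiral Josiphos-type bisphosphine (5 mol %), NaOt-Bu (10 mol %), MeOH, THF, 0 °C; then NaBO3·4H2O, THF/H2O, rt
Reagents that add atoms: bis(pinacolato)diboron, CC1(C)OB(OC1(C)C)B1OC(C)(C)C(C)(C)O1 (boron of 12); sodium perborate, [Na+].[O-]OB=O (oxygen of 13)
Why: Copper(I)-catalysed conjugate borylation of the less substituted Δ7 enone (the Δ2 enone is β,β-disubstituted) followed by stereoretentive C–B oxidation; the two faces of the Δ7 enone are flanked by the two near-equivalent one-carbon bridges, so the chiral ligand should decide the face and deliver boron to give the 7R alcohol.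

Step 9
Reactants: 13 (4R,5S,7R,10R,11R)-7-hydroxylongipin-2-ene-1,9-dione; 14 3-methylbut-2-enal
Product: 15 (4R,5S,7R,9R,10R,11R)-9-hydroxy-1-oxolongipin-2-en-7-yl 3-methylbut-2-enoate
Conditions: SmI2 (30 mol %, premixed with 14), 14 (5 equiv), THF, −10 °C
Reagents that add atoms: none
Why: Evans–Tishchenko reduction: the samarium-bound hemiacetal formed from the C7 hydroxyl and the aldehyde delivers hydride intramolecularly to the C9 ketone from the face of the C7 oxygen, giving the 1,3-anti (9R) alcohol and leaving the oxidised aldehyde as the C7 senecioate; premixing the catalyst with the aldehyde avoids free Sm(II), which could reduce the strained 1,4-diketone.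

Step 10
Reactants: 15 (4R,5S,7R,9R,10R,11R)-9-hydroxy-1-oxolongipin-2-en-7-yl 3-methylbut-2-enoate; 16 (E)-2-methylbut-2-enoyl chloride
Product: 17 (4R,5S,7R,9R,10R,11R)-7-(3-methylbut-2-enoyloxy)-9-[(E)-2-methylbut-2-enoyloxy]longipin-2-en-1-one (CNP0277258.1)
Conditions: Et3N, DMAP, CH2Cl2, 0 °C to rt
Reagents that add atoms: none
Why: DMAP-catalysed esterification of the hindered secondary alcohol with the E acid chloride, which carries the tiglate geometry in from the reagent; no ring stereocenter is touched.

**Compound list**

1 | 4,4-dimethylcyclohex-2-en-1-one | O=C1C=CC(C)(C)CC1 | starting material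
2 | 4,4-dimethylcyclohexa-2,5-dien-1-one | O=C1C=CC(C)(C)C=C1 | intermediate
3 | (E)-pent-3-en-2-one | C/C=C/C(C)=O | starting material
4 | (E)-2-(tert-butyldimethylsilyloxy)penta-1,3-diene | C=C(O[Si](C)(C)C(C)(C)C)/C=C/C | intermediate
5 | (4aR,8S,8aS)-6-(tert-butyldimethylsilyloxy)-4,4,8-trimethyl-4a,5,8,8a-tetrahydronaphthalen-1(4H)-one, cis-fused | O=C1C=CC(C)(C)[C@@H]2CC(O[Si](C)(C)C(C)(C)C)=C[C@H](C)[C@H]12 | intermediate
6 | lithium aldolate of 5 with acetaldehyde at C8a (not isolated) | O=C1C=CC(C)(C)[C@@H]2CC(O[Si](C)(C)C(C)(C)C)=C[C@H](C)C12C(C)O[Li] | intermediate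
7 | O-phenyl thionocarbonate of the C8a 1-hydroxyethyl aldol of 5 | O=C1C=CC(C)(C)[C@@H]2CC(O[Si](C)(C)C(C)(C)C)=C[C@H](C)C12C(C)OC(=S)Oc1ccccc1 | intermediate
8 | (1S,7R,11R)-9-(tert-butyldimethylsilyloxy)-2,6,6,11-tetramethylbicyclo[5.4.0]undeca-4,9-dien-3-one, cis-fused, C2 epimers | O=C1C=CC(C)(C)[C@@H]2CC(O[Si](C)(C)C(C)(C)C)=C[C@H](C)[C@@H]2C1C | intermediate
9 | (1S,7R)-2,6,6,11-tetramethylbicyclo[5.4.0]undeca-4,10-diene-3,9-dione, cis-fused, C2 epimers | O=C1C=CC(C)(C)[C@@H]2CC(=O)C=C(C)[C@@H]2C1C | intermediate
10 | dilithium bis-dienolate of 9 (O3,O9-dilithio, enolate double bonds C2=C3 and C8=C9; not isolated) | [Li]OC1=C(C)[C@H]2C(C)=CC(O[Li])=C[C@H]2C(C)(C)C=C1 | intermediate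
11 | (4R,5S,10R,11R)-longipina-2,7-diene-1,9-dione | O=C1C=CC(C)(C)[C@@H]2[C@H]3C(=O)C=C(C)[C@@H]2[C@]31C | intermediate
12 | 7-(pinacolboryl)longipin-2-ene-1,9-dione, boron on the face that becomes the 7R hydroxyl (not isolated) | O=C1C[C@@H](B2OC(C)(C)C(C)(C)O2)C(C)(C)[C@@H]3[C@H]4C(=O)C=C(C)[C@@H]3[C@]41C | intermediate
13 | (4R,5S,7R,10R,11R)-7-hydroxylongipin-2-ene-1,9-dione | O=C1C[C@@H](O)C(C)(C)[C@@H]2[C@H]3C(=O)C=C(C)[C@@H]2[C@]31C | intermediate
14 | 3-methylbut-2-enal | CC(C)=CC=O | starting material
15 | (4R,5S,7R,9R,10R,11R)-9-hydroxy-1-oxolongipin-2-en-7-yl 3-methylbut-2-enoate | O[C@@H]1C[C@@H](OC(=O)C=C(C)C)C(C)(C)[C@@H]2[C@H]3C(=O)C=C(C)[C@@H]2[C@]31C | intermediate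
16 | (E)-2-methylbut-2-enoyl chloride | C/C=C(\C)C(Cl)=O | starting material
17 | (4R,5S,7R,9R,10R,11R)-7-(3-methylbut-2-enoyloxy)-9-[(E)-2-methylbut-2-enoyloxy]longipin-2-en-1-one | C/C=C(\C)C(=O)O[C@@H]1C[C@@H](OC(=O)C=C(C)C)C(C)(C)[C@@H]2[C@H]3C(=O)C=C(C)[C@@H]2[C@]31C | target

Total step count: 10. Longest linear sequence: 9 steps (steps 1, 3, 4, 5, 6, 7, 8, 9, 10).

**Steps most likely to fail**

1. Step 7 (Proposed new method). The strained 4-exo closure may lose to intermolecular coupling, to simple re-protonation, or to over-oxidation of the enolates. Fallback with known chemistry, from 9 back to 11: double kinetic silylation (LDA, TMSCl, −78 °C) would give the bis(trimethylsilyl) dienol ether F1. One equivalent of NBS at −78 °C should brominate the unhindered disubstituted enol ether terminus (C8) and give the α′-bromo enone F2, in which the tetrasubstituted C2 silyl enol ether is kept. Fluoride (TBAF, THF) would then unmask the C2 enolate, which displaces the bromide in an intramolecular enolate C-alkylation (4-exo-tet, the mode long used to close bicyclo[3.1.1]heptanones) to give 11.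

2. Step 5. Hydrogen transfer to the secondary radical may outrun the acyl shift, or hydrogen may be delivered to the wrong face of the ring-fusion radical. Fallback, from 5 back to 9, by an ionic ring enlargement that keeps the Diels–Alder ring fusion: conjugate reduction of 5 with [(Ph3P)CuH]6 would give the saturated cis-decalone F3. Addition of 1-(phenylseleno)ethyllithium gives the β-hydroxy selenide F4. Activation of selenium (TlOEt, CHCl3) should trigger semipinacol ring enlargement, with migration of the more substituted ring-fusion carbon with retention, to the ring-enlarged ketone F5. Kinetic enolisation toward the methylene (LDA, TMSCl) gives the trimethylsilyl enol ether F6, and Saegusa–Ito oxidation of both silyl enol ethers with Pd(OAc)2 returns to 9.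

3. Step 8. The copper–boryl addition may show poor facial selectivity at C7 or compete at the Δ2 enone. Fallback, from 11 back to 13: nucleophilic epoxidation of the less substituted enone (t-BuOOH, DBU) would give the 7,8-epoxy ketone F7 under substrate control. Reductive opening at the α-carbon with Na[PhSeB(OEt)3] (from (PhSe)2 and NaBH4 in EtOH) gives the β-hydroxy ketone 13; this selenium reagent avoids Sm(II), which could cleave the 1,4-diketone.

**Further compounds**

F1 | step 7 | bis(trimethylsilyl) dienol ether of 9 (O3,O9-disilyl) | C[Si](C)(C)OC1=C(C)[C@H]2C(C)=CC(O[Si](C)(C)C)=C[C@H]2C(C)(C)C=C1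
F2 | step 7 | 8-bromo derivative of 9 with the C2=C3 trimethylsilyl enol ether kept | C[Si](C)(C)OC1=C(C)[C@H]2C(C)=CC(=O)C(Br)[C@H]2C(C)(C)C=C1
F3 | step 5 | 2,3-dihydro derivative of 5 (saturated cis-decalone) | O=C1CCC(C)(C)[C@@H]2CC(O[Si](C)(C)C(C)(C)C)=C[C@H](C)[C@H]12
F4 | step 5 | β-hydroxy selenide from F3 and 1-(phenylseleno)ethyllithium | OC1(C(C)[Se]c3ccccc3)CCC(C)(C)[C@@H]2CC(O[Si](C)(C)C(C)(C)C)=C[C@H](C)[C@H]12
F5 | step 5 | 9-(tert-butyldimethylsilyloxy)-2,6,6,11-tetramethylbicyclo[5.4.0]undec-9-en-3-one, cis-fused | O=C1CCC(C)(C)[C@@H]2CC(O[Si](C)(C)C(C)(C)C)=C[C@H](C)[C@@H]2C1C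
F6 | step 5 | C3=C4 trimethylsilyl enol ether of F5 | C[Si](C)(C)OC1=CCC(C)(C)[C@@H]2CC(O[Si](C)(C)C(C)(C)C)=C[C@H](C)[C@@H]2C1C
F7 | step 8 | 7,8-epoxylongipin-2-ene-1,9-dione, epoxide on the face of the 7R oxygen | O=C1[C@H]2O[C@H]2C(C)(C)[C@@H]3[C@H]4C(=O)C=C(C)[C@@H]3[C@]41C
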